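The ratio in which target and isomer of the product grow is, moment by moment, a ratio of two rates, and the ratio of their amounts adds these moments up. If each product comes from its own conformer on the same catalyst, the catalyst cancels and the rate ratio is S·c(starting material)/c(other conformer), with S the selectivity factor.

| flask | starting material | other conformer | precatalyst | remark | time |
|---|---|---|---|---|---|
| spring | 0.56 M | 0.40 M | 2 mM | run made earlier |  |
| midnight | 0.88 M | 0.40 M | 2 mM | run made earlier |  |
| flask | 0.40 M | 0.400 M | 2.0 mM |  | 15 d |

- spring (time / d: target / %, isomer of the product / %): 1.67: 6, 0; 4.00: 7, 2; 5.00: 13, 7; 8.00: 18, 7; 10.0: 25, 7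
- midnight (time / d: target / %, isomer of the product / %): 1.67: 5, 5; 4.00: 11, 4; 5.00: 12, 3; 8.00: 20, 7; 10.0: 25, 7

(readings scatter by 1.5 percentage points)

1. ratio of target to isomer of the product at 8.0 h
2. ratio of target to isomer of the product at 2.5 d
3. ratio of target to isomer of the product at 15 d

In the flask, c(starting material)/c(other conformer) at the start is 1.00: this is the charge ratio, which I carry. It stands lower than in the spring run, 1.40, or the midnight run, 2.20. Yet both runs read 25% against 7% at 10.0 d, a ratio of 3.57, with a scatter of 1.5 percentage points on each reading. So I read the conformers as equilibrated by then (the Curtin–Hammett case), and I expect the flask near 3.57 at 15 d. Early on, the flask should still follow its charge ratio, but the first readings, 6% against 0% in the spring run and 5% against 5% in the midnight run, are too scattered to give me a number.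

The forecast gives 2.7, 2.9 and 3.2, holding that “the ratio is set independent of charge at about 3”. Its late value is lower than my reading.

The flask gives 6.24, 3.42 and 3.01.

    starting material ⇌ other conformer (K = 2.85, k = 1.91 × 10⁻⁵ s⁻¹)
    starting material + catalyst → catalyst + target (k = 0.00588 M⁻¹ s⁻¹)
    catalyst + other conformer → catalyst + isomer of the product (k = 6.69 × 10⁻⁴ M⁻¹ s⁻¹)
    2 catalyst ⇌ resting dimer (K = 18100 M⁻¹, k = 0.00564 M⁻¹ s⁻¹)
    precatalyst ⇌ catalyst (K = 1.01, k = 5.49 × 10⁻⁶ s⁻¹)
    catalyst ⇌ dormant form (K = 4.77, k = 1.42 × 10⁻⁴ s⁻¹)

At 8.0 h the flask stands at 6.24. Its c(starting material)/c(other conformer) falls from the charge ratio 1.00 to 0.355 at 1.50 d and 0.337 at 15.0 d. A neighbouring flask with 0.68 M of other conformer has a charge ratio of 0.588, so scaling the flask's early ratio by 0.588 over 1.00 gives 3.67. That neighbour stands at 4.35 at 8.0 h and at 2.98 at 15 d.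

Readings and results stem from a simulated flask with constants of no real substance; scatter was added.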